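**Retrosynthetic overview**

1. The target comes from protected digallate 11 by desilylation at O7 and hydrogenolysis of nine benzyl ethers; both gallates are put on in one acylation of the (2R,3R)-flavan-3,5-diol 9.
2. Diol 9 comes from racemic flavan-3-one 8 by asymmetric transfer hydrogenation with dynamic kinetic resolution, which sets C2 and C3 (cis) together; 8 comes from hydrolysis of the 3-benzyloxy-2H-chromene 7.
3. Ring C (the pyran) is the only ring made, and it is made in step 3: resorcinol 2 and α-benzyloxy enal 5 combine, C4–C4a by condensation and O1–C2 by oxa-6π closure of an ortho-quinone methide. Rings A and B and the galloyl rings are bought as arenes.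
4. Enabling feature: in ring A, C4a lies between two oxygen-bearing carbons (C5 and C8a). In 2 both are free OH, so either one can close ring C to the same chromene, and the one left over is the O5–H that must be galloylated. The silyl ether on O7 screens the other two ring-A carbons, and O3, carried as the α-alkoxy group of the enal, switches off conjugate addition.
5. Enal 5 comes from an aldol condensation of aldehyde 3 with (benzyloxy)acetaldehyde 4; resorcinol 2 comes from phloroglucinol 1.

Key step: step 3

Assumption: the target is read as the natural (2R,3R), 2,3-cis (epi) series, and 3,4,5-tris(benzyloxy)benzoyl chloride 10 is taken as purchased (otherwise it is one step from the commercial acid with oxalyl chloride).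

**Step 1**
Reactants: 1 phloroglucinol (benzene-1,3,5-triol, 3 equiv)
Product: 2 5-[(triisopropylsilyl)oxy]benzene-1,3-diol
Conditions: i-Pr3SiCl (1 equiv), imidazole, DMF, 0 °C to rt; excess 1 removed by aqueous wash
Reagents that add atoms: triisopropylsilyl chloride, CC(C)[Si](Cl)(C(C)C)C(C)C
Why: Statistical mono-O-silylation (silyl ether formation) of the threefold-symmetric triphenol should work because the silicon electrophile reacts only at oxygen and the excess of cheap, water-soluble 1 limits bis-silylation.

**Step 2**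
Reactants: 3 3,4,5-tris(benzyloxy)benzaldehyde; 4 (benzyloxy)acetaldehyde
Product: 5 (2Z)-2-(benzyloxy)-3-[3,4,5-tris(benzyloxy)phenyl]prop-2-enal
Conditions: NaOH (2 M aq., 0.3 equiv), MeOH/THF, 0 °C to rt, slow addition of 4
Reagents that add atoms: none
Why: A crossed aldol (Claisen–Schmidt) condensation between the non-enolisable aryl aldehyde and the α-alkoxy aldehyde, with E1cB dehydration, should give the conjugated enal as the thermodynamically preferred (Z)-isomer (aryl trans to formyl), slow addition of 4 limiting its self-condensation.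

**Step 3**
Reactants: 2 5-[(triisopropylsilyl)oxy]benzene-1,3-diol; 5 (2Z)-2-(benzyloxy)-3-[3,4,5-tris(benzyloxy)phenyl]prop-2-enal
Product: 7 rac-3-(benzyloxy)-2-[3,4,5-tris(benzyloxy)phenyl]-7-[(triisopropylsilyl)oxy]-2H-chromen-5-ol, via ortho-quinone methide 6 (not isolated)
Conditions: ethylenediammonium diacetate (20 mol %), toluene, 4 Å molecular sieves, 90 °C
Reagents that add atoms: none
Why: The primary ammonium acetate converts enal 5 into its iminium ion, the carbon of 2 that lies between the two free hydroxyls adds to the iminium carbon (1,2-addition) to make the C4–C4a bond, and loss of the amine gives ortho-quinone methide 6, a 1-oxatriene that closes thermally to make the O1–C2 bond and restore the arene. The closest known reaction type is the amine-catalysed formal [3+3] annulation (Knoevenagel condensation then oxa-6π electrocyclisation) of resorcinols and cyclic 1,3-diones with enals to give 2H-chromenes. Ring C closes by disrotatory oxa-6π electrocyclisation of the O=C8a–C4a=C4–C3=C2 unit, and because both carbons flanking C4a carry oxygen the closure is possible from either geometry of the exocyclic double bond and leads to one constitution. The only new stereocentre, C2, is formed racemic on purpose: nothing controls it here because it becomes enolisable in ketone 8 and is set in step 5. The step needs site selectivity on ring A and 1,2- over 1,4-selectivity on the enal: the triisopropylsilyl ether on O7 screens both carbons next to it, so that only the carbon between the two hydroxyls reacts and a second annulation on the remaining hydroxyl is blocked, and the α-benzyloxy group makes the aryl-bearing carbon of 5 the electron-rich end of an enol ether, which disfavours conjugate addition.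

**Step 4**
Reactants: 7 rac-3-(benzyloxy)-2-[3,4,5-tris(benzyloxy)phenyl]-7-[(triisopropylsilyl)oxy]-2H-chromen-5-ol
Product: 8 rac-5-hydroxy-2-[3,4,5-tris(benzyloxy)phenyl]-7-[(triisopropylsilyl)oxy]-2H-chromen-3(4H)-one
Conditions: HCl (2 M aq.), THF, rt, under argon; used directly in step 5
Reagents that add atoms: water, O
Why: Acid-catalysed enol ether hydrolysis (protonation at C4, addition of water to the C3 oxocarbenium ion, loss of benzyl alcohol) should unmask the ketone while the aryl silyl ether and aryl benzyl ethers, which are stable to dilute acid, stay in place.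

**Step 5**
Reactants: 8 rac-5-hydroxy-2-[3,4,5-tris(benzyloxy)phenyl]-7-[(triisopropylsilyl)oxy]-2H-chromen-3(4H)-one
Product: 9 (2R,3R)-2-[3,4,5-tris(benzyloxy)phenyl]-7-[(triisopropylsilyl)oxy]-3,4-dihydro-2H-chromene-3,5-diol
Conditions: RuCl(p-cymene)[(R,R)-TsDPEN] (2 mol %), HCO2H/Et3N (5:2), DMF, 30 °C
Reagents that add atoms: none
Why: In a Noyori–Ikariya asymmetric transfer hydrogenation with dynamic kinetic resolution, the C2–H (benzylic, α to the ketone and to O1) should epimerise through the enol under the amine buffer while the divalent ruthenium hydride of the N-tosyl-1,2-diphenylethylenediamine complex reduces one ketone enantiomer faster, hydride arriving anti to the C2 aryl group to give the 2,3-cis alcohol, and the (R,R)-ligand is chosen to deliver hydride to the face that gives 3R when the C2 side takes the place of the aryl group of an aryl alkyl ketone in the usual model.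

**Step 6**
Reactants: 9 (2R,3R)-2-[3,4,5-tris(benzyloxy)phenyl]-7-[(triisopropylsilyl)oxy]-3,4-dihydro-2H-chromene-3,5-diol; 10 3,4,5-tris(benzyloxy)benzoyl chloride (2.6 equiv)
Product: 11 (2R,3R)-2-[3,4,5-tris(benzyloxy)phenyl]-7-[(triisopropylsilyl)oxy]-3,4-dihydro-2H-chromene-3,5-diyl bis[3,4,5-tris(benzyloxy)benzoate]
Conditions: Et3N, DMAP (cat.), CH2Cl2, 0 °C to rt
Reagents that add atoms: none
Why: DMAP-catalysed esterification with the acid chloride should acylate both the phenolic O5–H and the secondary O3–H in one operation without touching either stereocentre, O7 being blocked as its silyl ether.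

**Step 7**
Reactants: 11 (2R,3R)-2-[3,4,5-tris(benzyloxy)phenyl]-7-[(triisopropylsilyl)oxy]-3,4-dihydro-2H-chromene-3,5-diyl bis[3,4,5-tris(benzyloxy)benzoate]
Product: 12 (2R,3R)-7-hydroxy-2-[3,4,5-tris(benzyloxy)phenyl]-3,4-dihydro-2H-chromene-3,5-diyl bis[3,4,5-tris(benzyloxy)benzoate]
Conditions: Bu4NF (1.1 equiv), AcOH (1.2 equiv), THF, 0 °C
Reagents that add atoms: none
Why: Fluoride-mediated cleavage of the aryl silyl ether, buffered with acetic acid so that the liberated phenol is protonated at once, should free O7–H without attack on the aryl or alkyl gallate esters, which have no neighbouring hydroxyl to migrate to.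

**Step 8**
Reactants: 12 (2R,3R)-7-hydroxy-2-[3,4,5-tris(benzyloxy)phenyl]-3,4-dihydro-2H-chromene-3,5-diyl bis[3,4,5-tris(benzyloxy)benzoate]
Product: 13 epigallocatechin 3,5-digallate, (2R,3R)-7-hydroxy-2-(3,4,5-trihydroxyphenyl)-3,4-dihydro-2H-chromene-3,5-diyl bis(3,4,5-trihydroxybenzoate)
Conditions: H2 (1 atm), Pd(OH)2/C, THF/MeOH, rt
Reagents that add atoms: none
Why: Catalytic hydrogenolysis of the nine aryl benzyl ethers under neutral conditions should leave the two esters, the C2–O1 bond and both stereocentres intact, as in the final step of related gallated flavan-3-ol syntheses.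

**Compound list**

1 | phloroglucinol (benzene-1,3,5-triol) | Oc1cc(O)cc(O)c1 | starting material
2 | 5-[(triisopropylsilyl)oxy]benzene-1,3-diol | Oc1cc(O)cc(O[Si](C(C)C)(C(C)C)C(C)C)c1 | intermediate
3 | 3,4,5-tris(benzyloxy)benzaldehyde | O=Cc1cc(OCc2ccccc2)c(OCc2ccccc2)c(OCc2ccccc2)c1 | starting material
4 | (benzyloxy)acetaldehyde | O=CCOCc1ccccc1 | starting material
5 | (2Z)-2-(benzyloxy)-3-[3,4,5-tris(benzyloxy)phenyl]prop-2-enal | O=C/C(OCc1ccccc1)=C/c1cc(OCc2ccccc2)c(OCc2ccccc2)c(OCc2ccccc2)c1 | intermediate
6 | ortho-quinone methide, 6-{(2Z)-2-(benzyloxy)-3-[3,4,5-tris(benzyloxy)phenyl]prop-2-en-1-ylidene}-5-hydroxy-3-[(triisopropylsilyl)oxy]cyclohexa-2,4-dien-1-one | O=C1C=C(O[Si](C(C)C)(C(C)C)C(C)C)C=C(O)C1=C/C(OCc1ccccc1)=C/c1cc(OCc2ccccc2)c(OCc2ccccc2)c(OCc2ccccc2)c1 | intermediate (not isolated)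
7 | rac-3-(benzyloxy)-2-[3,4,5-tris(benzyloxy)phenyl]-7-[(triisopropylsilyl)oxy]-2H-chromen-5-ol | Oc1cc(O[Si](C(C)C)(C(C)C)C(C)C)cc2c1C=C(OCc1ccccc1)C(c1cc(OCc3ccccc3)c(OCc3ccccc3)c(OCc3ccccc3)c1)O2 | intermediate
8 | rac-5-hydroxy-2-[3,4,5-tris(benzyloxy)phenyl]-7-[(triisopropylsilyl)oxy]-2H-chromen-3(4H)-one | Oc1cc(O[Si](C(C)C)(C(C)C)C(C)C)cc2c1CC(=O)C(c1cc(OCc3ccccc3)c(OCc3ccccc3)c(OCc3ccccc3)c1)O2 | intermediate
9 | (2R,3R)-2-[3,4,5-tris(benzyloxy)phenyl]-7-[(triisopropylsilyl)oxy]-3,4-dihydro-2H-chromene-3,5-diol | Oc1cc(O[Si](C(C)C)(C(C)C)C(C)C)cc2c1C[C@@H](O)[C@@H](c1cc(OCc3ccccc3)c(OCc3ccccc3)c(OCc3ccccc3)c1)O2 | intermediate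
10 | 3,4,5-tris(benzyloxy)benzoyl chloride | O=C(Cl)c1cc(OCc2ccccc2)c(OCc2ccccc2)c(OCc2ccccc2)c1 | starting material
11 | (2R,3R)-2-[3,4,5-tris(benzyloxy)phenyl]-7-[(triisopropylsilyl)oxy]-3,4-dihydro-2H-chromene-3,5-diyl bis[3,4,5-tris(benzyloxy)benzoate] | O=C(Oc1cc(O[Si](C(C)C)(C(C)C)C(C)C)cc2c1C[C@@H](OC(=O)c1cc(OCc3ccccc3)c(OCc3ccccc3)c(OCc3ccccc3)c1)[C@@H](c1cc(OCc3ccccc3)c(OCc3ccccc3)c(OCc3ccccc3)c1)O2)c1cc(OCc2ccccc2)c(OCc2ccccc2)c(OCc2ccccc2)c1 | intermediate
12 | (2R,3R)-7-hydroxy-2-[3,4,5-tris(benzyloxy)phenyl]-3,4-dihydro-2H-chromene-3,5-diyl bis[3,4,5-tris(benzyloxy)benzoate] | O=C(Oc1cc(O)cc2c1C[C@@H](OC(=O)c1cc(OCc3ccccc3)c(OCc3ccccc3)c(OCc3ccccc3)c1)[C@@H](c1cc(OCc3ccccc3)c(OCc3ccccc3)c(OCc3ccccc3)c1)O2)c1cc(OCc2ccccc2)c(OCc2ccccc2)c(OCc2ccccc2)c1 | intermediate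
13 | epigallocatechin 3,5-digallate, (2R,3R) | O=C(Oc1cc(O)cc2c1C[C@@H](OC(=O)c1cc(O)c(O)c(O)c1)[C@@H](c1cc(O)c(O)c(O)c1)O2)c1cc(O)c(O)c(O)c1 | target

**Step count**

Total: 8 steps. Longest linear sequence: 7 steps (1, 3, 4, 5, 6, 7, 8 from phloroglucinol; equally 2 to 8 from aldehyde 3).

**Steps most likely to fail**

Step 3. What may go wrong is slow condensation at the hindered α-alkoxy aldehyde, with conjugate addition of the resorcinol or attack through a silyl-flanked ring carbon taking over. The fallback builds the two bonds one after the other; it sets out from 2 and 3 and comes back at 8. CH2=CHMgBr (THF, 0 °C) would add to 3 to give the allylic alcohol 1-[3,4,5-tris(benzyloxy)phenyl]prop-2-en-1-ol F1. Friedel–Crafts allylation of 2 with F1 (H2SO4 on SiO2, CH2Cl2, rt), through the cinnamyl cation attacked at its unsubstituted end, should give the (E)-2-cinnamylresorcinol F2. Dehydrogenative cyclisation of F2 with DDQ (benzene, rt), which generates an ortho-quinone methide by hydride abstraction at the doubly activated CH2, should give the 2H-chromene F3. Hydroboration–oxidation (BH3·THF, then NaBO3·4H2O) should give the racemic 2,3-trans-flavan-3-ol F4, boron adding anti to the aryl group, and oxidation (SO3·pyridine, DMSO, i-Pr2NEt) would return ketone 8, where the configuration is again of no consequence.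

Step 5. What may go wrong is racemisation at C2 that is slower than reduction, which would erode the enantiomeric and cis/trans purity, or a sense of induction opposite to the model. The sense would be checked on the first run against the natural series, and the antipodal complex is equally available. The fallback replaces catalyst control by substrate control plus resolution; it sets out from 8 and comes back at 9. LiBH(s-Bu)3 (THF, −78 °C) should reduce 8 from the face opposite the C2 aryl group to the racemic 2,3-cis alcohol F5, whose enantiomers would be separated by preparative chromatography on a chiral stationary phase, the (2R,3R)-enantiomer being 9.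

Step 4. What may go wrong is acid-induced ionisation of the 2-aryl-2H-chromene, with hydride transfer between molecules (disproportionation towards a flavylium salt), competing with enol ether hydrolysis. The fallback brings in the C3 oxygen by hydroboration instead of carrying it as an enol ether; it sets out from 2 and 3 and comes back at 8. Wittig olefination of 3 with Ph3P=CHCHO (toluene, 80 °C) should give (2E)-3-[3,4,5-tris(benzyloxy)phenyl]prop-2-enal F6. Annulation of F6 with 2 under the conditions of step 3 should give the 2H-chromene F3, which is then taken on as above through the trans-alcohol F4 to ketone 8.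

**Further compounds**

F1 | step 3 | 1-[3,4,5-tris(benzyloxy)phenyl]prop-2-en-1-ol (racemic) | C=CC(O)c1cc(OCc2ccccc2)c(OCc2ccccc2)c(OCc2ccccc2)c1
F2 | step 3 | 2-{(2E)-3-[3,4,5-tris(benzyloxy)phenyl]prop-2-en-1-yl}-5-[(triisopropylsilyl)oxy]benzene-1,3-diol | Oc1cc(O[Si](C(C)C)(C(C)C)C(C)C)cc(O)c1C/C=C/c1cc(OCc2ccccc2)c(OCc2ccccc2)c(OCc2ccccc2)c1
F3 | step 3 | rac-2-[3,4,5-tris(benzyloxy)phenyl]-7-[(triisopropylsilyl)oxy]-2H-chromen-5-ol | Oc1cc(O[Si](C(C)C)(C(C)C)C(C)C)cc2c1C=CC(c1cc(OCc3ccccc3)c(OCc3ccccc3)c(OCc3ccccc3)c1)O2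
F4 | step 3 | rac-(2R,3S)-2-[3,4,5-tris(benzyloxy)phenyl]-7-[(triisopropylsilyl)oxy]-3,4-dihydro-2H-chromene-3,5-diol (2,3-trans, racemate, one enantiomer drawn) | Oc1cc(O[Si](C(C)C)(C(C)C)C(C)C)cc2c1C[C@H](O)[C@@H](c1cc(OCc3ccccc3)c(OCc3ccccc3)c(OCc3ccccc3)c1)O2
F5 | step 5 | rac-(2R,3R)-2-[3,4,5-tris(benzyloxy)phenyl]-7-[(triisopropylsilyl)oxy]-3,4-dihydro-2H-chromene-3,5-diol (2,3-cis, racemate, one enantiomer drawn) | Oc1cc(O[Si](C(C)C)(C(C)C)C(C)C)cc2c1C[C@@H](O)[C@@H](c1cc(OCc3ccccc3)c(OCc3ccccc3)c(OCc3ccccc3)c1)O2
F6 | step 4 | (2E)-3-[3,4,5-tris(benzyloxy)phenyl]prop-2-enal | O=C/C=C/c1cc(OCc2ccccc2)c(OCc2ccccc2)c(OCc2ccccc2)c1
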